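**Retrosynthetic overview**

1. Target ⇒ Shi epoxidation (last step) of the isolated trisubstituted alkene; before that, acetonide removal and the ester C–O bond between cis-hydroxy lactone 18 and dienoic acid 25.
2. 18 ⇒ ketolactone 17 ⇒ Achmatowicz ring expansion of furyl carbinol 15; the furan is the masked C2–C5 unit and its C2 becomes the C5 carbonyl.
3. 15 ⇒ alkyl–alkenyl coupling (C4'–C5') and keto acid 5. Key C5–C6 bond: 2-furylzinc (acyl anion equivalent) opens meso-2,4-dimethylglutaric anhydride enantioselectively, fixing C1' and C3' in the same step; C6 is then set by transfer hydrogenation.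
4. 25 ⇒ Horner–Wadsworth–Emmons and Wittig olefinations ⇒ aldehyde 20 ⇒ asymmetric hydroformylation of a dihydrodioxepine.
5. Ring order: δ-lactone 7 (temporary, step 2) → pyranone ring (step 6) → oxirane (step 14); the furan and dioxepane rings are bought.

Convention and assumption: lactone atoms are O1, C2(=O), C3=C4, C5 (O-acyl), C6; side-chain carbons are C1'–C6'; in steps 1 and 9 the named ligand enantiomer is assumed to give the sense shown, otherwise its antipode is used.

**Route**

Step 1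
Reactants: 1 meso-2,4-dimethylglutaric anhydride; 2 furan
Product: 5 (2R,4S)-5-(furan-2-yl)-2,4-dimethyl-5-oxopentanoic acid, via 2-furyllithium 3 (not isolated), via 2-furylzinc chloride 4 (not isolated)
Conditions: 2, n-BuLi, THF, 0 °C; ZnCl2, 0 °C → rt; then 1, [Rh(nbd)Cl]2 (4 mol %), (S)-t-Bu-PHOX (8 mol %), THF, 50 °C; aq. HCl work-up (pH 3)
Reagents that add atoms: none
Why: Proposed new method: monovalent rhodium carrying the chiral P,N ligand inserts into one of the two enantiotopic acyl–oxygen bonds of the meso anhydride, the 2-furyl group is transferred from zinc and reductive elimination gives the ketone carboxylate, so the masked acyl anion (furan C2, later the C5 carbonyl) is joined to the acyl carbon that becomes C6, and the choice of carbonyl turns the two existing methyl centres into C1' (S) and C3' (R); the closest known reaction type is the rhodium/phosphinooxazoline-catalysed enantioselective opening of this same anhydride with alkylzinc halides and of meso succinic anhydrides with arylzinc reagents.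

Step 2
Reactants: 5 (2R,4S)-5-(furan-2-yl)-2,4-dimethyl-5-oxopentanoic acid
Product: 7 (3R,5S,6R)-6-(furan-2-yl)-3,5-dimethyloxan-2-one, via hydroxy acid 6 (not isolated)
Conditions: RuCl[(R,R)-TsDPEN](p-cymene) (1 mol %), HCO2H/Et3N (5:2), CH2Cl2, rt; then PPTS (cat.), toluene, 40 °C
Reagents that add atoms: none
Why: Noyori asymmetric transfer hydrogenation, in which the (R,R) catalyst treats the furyl group as the aryl partner and delivers hydride under catalyst control to give the (R) carbinol (C6) regardless of the weak bias of the α-methyl centre; mild acid then closes the δ-lactone.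

Step 3
Reactants: 7 (3R,5S,6R)-6-(furan-2-yl)-3,5-dimethyloxan-2-one
Product: 8 (1R,2S,4R)-1-(furan-2-yl)-2,4-dimethylpentane-1,5-diol
Conditions: LiAlH4, THF, 0 °C → rt
Reagents that add atoms: none
Why: Hydride reduction of a lactone to the 1,5-diol; no stereocentre is touched.

Step 4
Reactants: 8 (1R,2S,4R)-1-(furan-2-yl)-2,4-dimethylpentane-1,5-diol
Product: 10 (2R,4S,5R)-5-(furan-2-yl)-2,4-dimethyl-5-[(trimethylsilyl)oxy]pentyl 4-methylbenzenesulfonate, via hydroxy tosylate 9 (not isolated)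
Conditions: TsCl (1.05 equiv), pyridine, CH2Cl2, 0 °C; then TMSCl (1.2 equiv), 0 °C
Reagents that add atoms: p-toluenesulfonyl chloride, Cc1ccc(cc1)S(Cl)(=O)=O; chlorotrimethylsilane, C[Si](C)(C)Cl
Why: Selective sulfonylation of the primary hydroxyl over the hindered secondary furyl carbinol, followed by in-flask silylation of the latter so that no alkoxide (and no tetrahydropyran closure) can form in the coupling step.

Step 5
Reactants: 10 (2R,4S,5R)-5-(furan-2-yl)-2,4-dimethyl-5-[(trimethylsilyl)oxy]pentyl 4-methylbenzenesulfonate; 11 (E)-2-bromobut-2-ene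
Product: 15 (1R,2S,4R,6E)-1-(furan-2-yl)-2,4,6-trimethyloct-6-en-1-ol, via (Z)-but-2-en-2-yllithium 12 (not isolated), via (E)-but-2-en-2-ylmagnesium bromide 13 (not isolated), via silyl ether 14 (not isolated)
Conditions: 11, t-BuLi (2.0 equiv), Et2O, −78 °C; MgBr2·OEt2, −78 → 0 °C; then 10, Li2CuCl4 (5 mol %), THF, −20 → 0 °C; then K2CO3, MeOH, rt
Reagents that add atoms: none
Why: Bromine–lithium exchange and transmetalation to magnesium keep the alkene geometry (metal where bromine was), and copper-catalysed Kochi-type coupling of the alkenyl Grignard reagent with the primary tosylate forms the C4'–C5' bond with the (E) trisubstituted alkene; methanolysis removes the silyl ether.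

Step 6
Reactants: 15 (1R,2S,4R,6E)-1-(furan-2-yl)-2,4,6-trimethyloct-6-en-1-ol
Product: 16 (2R)-2-[(2S,4R,6E)-4,6-dimethyloct-6-en-2-yl]-6-hydroxy-2H-pyran-3(6H)-one (mixture of anomers at the lactol carbon)
Conditions: VO(acac)2 (5 mol %), t-BuOOH (1.5 equiv, decane), CH2Cl2, 0 °C → rt
Reagents that add atoms: tert-butyl hydroperoxide, CC(C)(C)OO
Why: Achmatowicz rearrangement in which hydroxyl-directed vanadium/peroxide oxidation of the furan and ring expansion give the pyranone with C6 untouched, while the remote, undirected trisubstituted alkene is not epoxidised by this catalyst; furan C2 is unmasked as the C5 carbonyl.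

Step 7
Reactants: 16 (2R)-2-[(2S,4R,6E)-4,6-dimethyloct-6-en-2-yl]-6-hydroxy-2H-pyran-3(6H)-one
Product: 17 (6R)-6-[(2S,4R,6E)-4,6-dimethyloct-6-en-2-yl]-2H-pyran-2,5(6H)-dione
Conditions: CrO3, H2SO4 (Jones reagent), acetone, 0 °C, 15 min
Reagents that add atoms: none
Why: Jones oxidation of the lactol to the lactone under acidic conditions that neither epimerise C6 (α to the ketone) nor touch the isolated alkene.

Step 8
Reactants: 17 (6R)-6-[(2S,4R,6E)-4,6-dimethyloct-6-en-2-yl]-2H-pyran-2,5(6H)-dione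
Product: 18 (5R,6R)-6-[(2S,4R,6E)-4,6-dimethyloct-6-en-2-yl]-5-hydroxy-5,6-dihydro-2H-pyran-2-one
Conditions: NaBH4, CeCl3·7H2O, MeOH/CH2Cl2, −78 °C
Reagents that add atoms: none
Why: Luche 1,2-reduction in which hydride adds to the C5 carbonyl of the nearly flat enedione ring from the face opposite the C6 side chain, so the new hydroxyl is cis to the side chain (5R), as expected for 6-alkyl pyran-2,5-diones.

Step 9
Reactants: 19 2,2-dimethyl-4,7-dihydro-1,3-dioxepine
Product: 20 (5R)-2,2-dimethyl-1,3-dioxepane-5-carbaldehyde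
Conditions: Rh(acac)(CO)2 (0.5 mol %), (S,S,S)-BisDiazaphos (0.6 mol %), CO/H2 (1:1, 10 bar), toluene, 40 °C
Reagents that add atoms: carbon monoxide, [C-]#[O+]
Why: Rhodium-catalysed asymmetric hydroformylation of a symmetrical cis-alkene (no regiochemical issue), the chiral ligand choosing between the two enantiotopic faces of the reacting alkene carbon to set the (R) centre that becomes C6 of the acid (about 85–95 % ee is recalled for this olefin class, and the minor enantiomer is removed as a diastereomer after step 12).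

Step 10
Reactants: 20 (5R)-2,2-dimethyl-1,3-dioxepane-5-carbaldehyde; 21 2-(triphenylphosphoranylidene)propanal
Product: 22 (2E)-3-[(5S)-2,2-dimethyl-1,3-dioxepan-5-yl]-2-methylprop-2-enal
Conditions: toluene, 80 °C
Reagents that add atoms: none
Why: Wittig olefination with a stabilised ylide gives the (E) trisubstituted enal without epimerising the α-centre, as with other β-alkoxy α-branched aldehydes (the descriptor changes from R to S only through priorities).

Step 11
Reactants: 22 (2E)-3-[(5S)-2,2-dimethyl-1,3-dioxepan-5-yl]-2-methylprop-2-enal; 23 diethylphosphonoacetic acid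
Product: 25 (2E,4E)-5-[(5S)-2,2-dimethyl-1,3-dioxepan-5-yl]-4-methylpenta-2,4-dienoic acid, via dilithio phosphonoacetate 24 (not isolated)
Conditions: 23, n-BuLi (2.0 equiv), THF, −78 → 0 °C; then 22, −78 °C → rt; cold dilute aq. HCl to pH 4
Reagents that add atoms: none
Why: Horner–Wadsworth–Emmons olefination with the phosphonoacetic acid dianion gives the (2E) acid directly, so no ester hydrolysis is needed and the acetonide stays on.

Step 12
Reactants: 18 (5R,6R)-6-[(2S,4R,6E)-4,6-dimethyloct-6-en-2-yl]-5-hydroxy-5,6-dihydro-2H-pyran-2-one; 25 (2E,4E)-5-[(5S)-2,2-dimethyl-1,3-dioxepan-5-yl]-4-methylpenta-2,4-dienoic acid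
Product: 26 (2R,3R)-2-[(2S,4R,6E)-4,6-dimethyloct-6-en-2-yl]-6-oxo-3,6-dihydro-2H-pyran-3-yl (2E,4E)-5-[(5S)-2,2-dimethyl-1,3-dioxepan-5-yl]-4-methylpenta-2,4-dienoate
Conditions: DCC, DMAP (10 mol %), CH2Cl2, 0 °C → rt
Reagents that add atoms: none
Why: Steglich esterification acylates the C5 hydroxyl with retention; the diastereomer arising from the minor enantiomer of 25 is separated here.

Step 13
Reactants: 26 the acetonide ester from step 12
Product: 27 (2R,3R)-2-[(2S,4R,6E)-4,6-dimethyloct-6-en-2-yl]-6-oxo-3,6-dihydro-2H-pyran-3-yl (2E,4E,6S)-8-hydroxy-6-(hydroxymethyl)-4-methylocta-2,4-dienoate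
Conditions: AcOH/THF/H2O (3:1:1), rt
Reagents that add atoms: none
Why: Acid-catalysed acetal hydrolysis; the seven-membered acetonide is cleaved by dilute acetic acid under conditions that leave the ester and the lactone intact, and it is done before the acid-sensitive epoxide exists.

Step 14
Reactants: 27 the diol ester from step 13
Product: 28 (2R,3R)-2-{(2S,4R)-4-methyl-5-[(2R,3R)-2,3-dimethyloxiran-2-yl]pentan-2-yl}-6-oxo-3,6-dihydro-2H-pyran-3-yl (2E,4E,6S)-8-hydroxy-6-(hydroxymethyl)-4-methylocta-2,4-dienoate (CNP0160449.2)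
Conditions: D-fructose-derived Shi ketone (1.0 equiv), KHSO5 (Oxone, 1.4 equiv), NaHCO3, aq. Na2EDTA, MeCN/dimethoxymethane, 0 °C, pH 8
Reagents that add atoms: potassium peroxymonosulfate, [K+].[O-]S(=O)(=O)OO
Why: Shi asymmetric epoxidation in which the chiral dioxirane attacks the only electron-rich alkene through the spiro transition state that gives (R,R) epoxides from (E) trisubstituted olefins (C5' R, C6' R), while the dienoate and enoate alkenes are electron-poor and react far more slowly and pH 8 spares the esters.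

**Compound list**

1 | meso-2,4-dimethylglutaric anhydride, (3R,5S)-3,5-dimethyloxane-2,6-dione | C[C@H]1C[C@@H](C)C(=O)OC1=O | starting material
2 | furan | c1ccoc1 | starting material
3 | 2-furyllithium | [Li]c1ccco1 | intermediate
4 | 2-furylzinc chloride | Cl[Zn]c1ccco1 | intermediate
5 | (2R,4S)-5-(furan-2-yl)-2,4-dimethyl-5-oxopentanoic acid | O=C(c1ccco1)[C@@H](C)C[C@@H](C)C(=O)O | intermediate
6 | (2R,4S,5R)-5-(furan-2-yl)-5-hydroxy-2,4-dimethylpentanoic acid | O[C@@H](c1ccco1)[C@@H](C)C[C@@H](C)C(=O)O | intermediate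
7 | (3R,5S,6R)-6-(furan-2-yl)-3,5-dimethyloxan-2-one | O1[C@@H](c2ccco2)[C@@H](C)C[C@@H](C)C1=O | intermediate
8 | (1R,2S,4R)-1-(furan-2-yl)-2,4-dimethylpentane-1,5-diol | O[C@@H](c1ccco1)[C@@H](C)C[C@@H](C)CO | intermediate
9 | (2R,4S,5R)-5-(furan-2-yl)-5-hydroxy-2,4-dimethylpentyl 4-methylbenzenesulfonate | O[C@@H](c1ccco1)[C@@H](C)C[C@@H](C)COS(=O)(=O)c1ccc(C)cc1 | intermediate
10 | (2R,4S,5R)-5-(furan-2-yl)-2,4-dimethyl-5-[(trimethylsilyl)oxy]pentyl 4-methylbenzenesulfonate | C[Si](C)(C)O[C@@H](c1ccco1)[C@@H](C)C[C@@H](C)COS(=O)(=O)c1ccc(C)cc1 | intermediate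
11 | (E)-2-bromobut-2-ene | C/C=C(\C)Br | starting material
12 | (Z)-but-2-en-2-yllithium (lithium where bromine was) | C/C=C(\C)[Li] | intermediate
13 | (E)-but-2-en-2-ylmagnesium bromide | C/C=C(\C)[Mg]Br | intermediate
14 | {[(1R,2S,4R,6E)-1-(furan-2-yl)-2,4,6-trimethyloct-6-en-1-yl]oxy}trimethylsilane | C[Si](C)(C)O[C@@H](c1ccco1)[C@@H](C)C[C@@H](C)C/C(C)=C/C | intermediate
15 | (1R,2S,4R,6E)-1-(furan-2-yl)-2,4,6-trimethyloct-6-en-1-ol | O[C@@H](c1ccco1)[C@@H](C)C[C@@H](C)C/C(C)=C/C | intermediate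
16 | (2R)-2-[(2S,4R,6E)-4,6-dimethyloct-6-en-2-yl]-6-hydroxy-2H-pyran-3(6H)-one | O=C1C=CC(O)O[C@@H]1[C@@H](C)C[C@@H](C)C/C(C)=C/C | intermediate
17 | (6R)-6-[(2S,4R,6E)-4,6-dimethyloct-6-en-2-yl]-2H-pyran-2,5(6H)-dione | O=C1C=CC(=O)O[C@@H]1[C@@H](C)C[C@@H](C)C/C(C)=C/C | intermediate
18 | (5R,6R)-6-[(2S,4R,6E)-4,6-dimethyloct-6-en-2-yl]-5-hydroxy-5,6-dihydro-2H-pyran-2-one | O[C@@H]1C=CC(=O)O[C@@H]1[C@@H](C)C[C@@H](C)C/C(C)=C/C | intermediate
19 | 2,2-dimethyl-4,7-dihydro-1,3-dioxepine | CC1(C)OCC=CCO1 | starting material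
20 | (5R)-2,2-dimethyl-1,3-dioxepane-5-carbaldehyde | O=C[C@@H]1CCOC(C)(C)OC1 | intermediate
21 | 2-(triphenylphosphoranylidene)propanal | CC(C=O)=P(c1ccccc1)(c1ccccc1)c1ccccc1 | starting material
22 | (2E)-3-[(5S)-2,2-dimethyl-1,3-dioxepan-5-yl]-2-methylprop-2-enal | O=C/C(C)=C/[C@@H]1CCOC(C)(C)OC1 | intermediate
23 | diethylphosphonoacetic acid | CCOP(=O)(OCC)CC(=O)O | starting material
24 | dilithio diethylphosphonoacetate | [Li+].[Li+].CCOP(=O)(OCC)[CH-]C(=O)[O-] | intermediate
25 | (2E,4E)-5-[(5S)-2,2-dimethyl-1,3-dioxepan-5-yl]-4-methylpenta-2,4-dienoic acid | OC(=O)/C=C/C(C)=C/[C@@H]1CCOC(C)(C)OC1 | intermediate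
26 | (2R,3R)-2-[(2S,4R,6E)-4,6-dimethyloct-6-en-2-yl]-6-oxo-3,6-dihydro-2H-pyran-3-yl (2E,4E)-5-[(5S)-2,2-dimethyl-1,3-dioxepan-5-yl]-4-methylpenta-2,4-dienoate | CC(/C=C/C(=O)O[C@@H]1C=CC(=O)O[C@@H]1[C@@H](C)C[C@@H](C)C/C(C)=C/C)=C\[C@@H]1CCOC(C)(C)OC1 | intermediate
27 | (2R,3R)-2-[(2S,4R,6E)-4,6-dimethyloct-6-en-2-yl]-6-oxo-3,6-dihydro-2H-pyran-3-yl (2E,4E,6S)-8-hydroxy-6-(hydroxymethyl)-4-methylocta-2,4-dienoate | CC(/C=C/C(=O)O[C@@H]1C=CC(=O)O[C@@H]1[C@@H](C)C[C@@H](C)C/C(C)=C/C)=C\[C@@H](CO)CCO | intermediate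
28 | (2R,3R)-2-{(2S,4R)-4-methyl-5-[(2R,3R)-2,3-dimethyloxiran-2-yl]pentan-2-yl}-6-oxo-3,6-dihydro-2H-pyran-3-yl (2E,4E,6S)-8-hydroxy-6-(hydroxymethyl)-4-methylocta-2,4-dienoate | CC(/C=C/C(=O)O[C@@H]1C=CC(=O)O[C@@H]1[C@@H](C)C[C@@H](C)C[C@@]1(C)O[C@@H]1C)=C\[C@@H](CO)CCO | target

**Step count and risks**

Total steps: 14. Longest linear sequence: 11 (steps 1–8, then 12–14); the acid branch is steps 9–11.

The three steps most likely to fail:

Step 1 (new combination of a heteroarylzinc reagent with the glutaric anhydride; risk of low ee, wrong sense or decarbonylation). Fallback, setting out from 1: the anhydride is desymmetrised with an oxygen nucleophile instead, by cinchona-alkaloid-mediated methanolysis (quinine or quinidine, whichever is found to deliver the sense shown; MeOH, toluene, −55 °C), to give the hemiester (2S,4R)-5-methoxy-2,4-dimethyl-5-oxopentanoic acid F1. Oxalyl chloride with catalytic DMF converts it into the acid chloride methyl (2R,4S)-5-chloro-2,4-dimethyl-5-oxopentanoate F2. Negishi acylation with 2-furylzinc chloride 4 (Pd(PPh3)4, THF, 0 °C) then forms the same C5–C6 bond and gives the keto ester methyl (2R,4S)-5-(furan-2-yl)-2,4-dimethyl-5-oxopentanoate F3. Transfer hydrogenation as in step 2 gives the hydroxy ester methyl (2R,4S,5R)-5-(furan-2-yl)-5-hydroxy-2,4-dimethylpentanoate F4, which closes with PPTS in toluene and comes back to the route at lactone 7.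

Step 8 (the facial selectivity of the hydride addition rests on a recalled analogy with simpler 6-alkyl pyrandiones and may turn out trans). Fallback, setting out from 17: if reduction gives mainly the trans alcohol (5S,6R)-6-[(2S,4R,6E)-4,6-dimethyloct-6-en-2-yl]-5-hydroxy-5,6-dihydro-2H-pyran-2-one F5, this alcohol is used as it is. Mitsunobu esterification with acid 25 (PPh3, DIAD, toluene, 0 °C) inverts C5 while forming the ester, and the route is rejoined at 26, replacing step 12.

Step 14 (competing epoxidation of the γ,δ-alkene of the dienoate, or ester/lactone hydrolysis in the aqueous buffer). Fallback, setting out from 18: the epoxide is introduced before any dienoate is present. Shi epoxidation of 18 under the same pH 8 conditions gives the epoxy alcohol (5R,6R)-5-hydroxy-6-{(2S,4R)-4-methyl-5-[(2R,3R)-2,3-dimethyloxiran-2-yl]pentan-2-yl}-5,6-dihydro-2H-pyran-2-one F6. DCC/DMAP coupling with 25 gives the epoxy ester acetonide (2R,3R)-2-{(2S,4R)-4-methyl-5-[(2R,3R)-2,3-dimethyloxiran-2-yl]pentan-2-yl}-6-oxo-3,6-dihydro-2H-pyran-3-yl (2E,4E)-5-[(5S)-2,2-dimethyl-1,3-dioxepan-5-yl]-4-methylpenta-2,4-dienoate F7. The labile seven-membered acetonide is then removed with PPTS in MeOH at 0 °C, arriving at target 28.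

**Further compounds**

F1 | step 1 | (2S,4R)-5-methoxy-2,4-dimethyl-5-oxopentanoic acid | OC(=O)[C@@H](C)C[C@@H](C)C(=O)OC
F2 | step 1 | methyl (2R,4S)-5-chloro-2,4-dimethyl-5-oxopentanoate | ClC(=O)[C@@H](C)C[C@@H](C)C(=O)OC
F3 | step 1 | methyl (2R,4S)-5-(furan-2-yl)-2,4-dimethyl-5-oxopentanoate | O=C(c1ccco1)[C@@H](C)C[C@@H](C)C(=O)OC
F4 | step 1 | methyl (2R,4S,5R)-5-(furan-2-yl)-5-hydroxy-2,4-dimethylpentanoate | O[C@@H](c1ccco1)[C@@H](C)C[C@@H](C)C(=O)OC
F5 | step 8 | (5S,6R)-6-[(2S,4R,6E)-4,6-dimethyloct-6-en-2-yl]-5-hydroxy-5,6-dihydro-2H-pyran-2-one | O[C@H]1C=CC(=O)O[C@@H]1[C@@H](C)C[C@@H](C)C/C(C)=C/C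
F6 | step 14 | (5R,6R)-5-hydroxy-6-{(2S,4R)-4-methyl-5-[(2R,3R)-2,3-dimethyloxiran-2-yl]pentan-2-yl}-5,6-dihydro-2H-pyran-2-one | O[C@@H]1C=CC(=O)O[C@@H]1[C@@H](C)C[C@@H](C)C[C@@]1(C)O[C@@H]1C
F7 | step 14 | (2R,3R)-2-{(2S,4R)-4-methyl-5-[(2R,3R)-2,3-dimethyloxiran-2-yl]pentan-2-yl}-6-oxo-3,6-dihydro-2H-pyran-3-yl (2E,4E)-5-[(5S)-2,2-dimethyl-1,3-dioxepan-5-yl]-4-methylpenta-2,4-dienoate | CC(/C=C/C(=O)O[C@@H]1C=CC(=O)O[C@@H]1[C@@H](C)C[C@@H](C)C[C@@]1(C)O[C@@H]1C)=C\[C@@H]1CCOC(C)(C)OC1
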